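**Plan**
- Retrosynthesis: ring C (the dihydropyranone) is cut at O1–C2 and C4–C4a, which leads back to the 2-iodo-5-methoxyphenyl ester of an (E)-3-(benzofuran-5-yl)acrylic acid. Then the ester C–O bond, the acrylic Cα=Cβ bond, and the furan ring (aryl–alkyne bond and furan O–C bond) are cut.
- Enabling feature (flavanone numbering): the C4 ketone sits on C4a of ring A, ortho to the ring oxygen O1 and para to the C7 methoxy group, and C2 is β to that ketone. An acyl group parked on O1 can therefore move to C4a by a 1,3-O→C shift started at an ortho C–I bond, and the released phenoxide O1 is placed for a 6-endo-trig oxa-Michael closure onto C2.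
- Forward order: benzofuran ring first (Sonogashira coupling with 5-endo-dig closure), then the acrylic acid chain (Knoevenagel–Doebner), then esterification with 2-iodo-5-methoxyphenol, and ring C last in one operation.
- Stereochemistry: the only stereocentre, C2 (S), is set in the last step by a cinchona thiourea catalyst during the oxa-Michael closure; no later step can racemise it.

Key step: step 4

Assumption: the quinidine- and quinine-derived thioureas are taken to give opposite senses of induction under the same conditions; the one that delivers the (S)-configured closure is used.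

**Step 1**
Reactants: 1 4-hydroxy-3-iodobenzaldehyde; 2 1-ethynyl-4-methoxybenzene
Product: 4 2-(4-methoxyphenyl)-1-benzofuran-5-carbaldehyde, via alkynylphenol 3 (not isolated)
Conditions: PdCl2(PPh3)2 (2 mol %), CuI (4 mol %), Et3N, DMF, degassed, 25 → 70 °C
Reagents that add atoms: none
Why: Sonogashira coupling gives alkynylphenol 3, whose phenol (made more acidic by the para aldehyde) should add 5-endo-dig to the metal-activated alkyne under the same conditions, a well-known domino heteroannulation of ortho-iodophenols to 2-arylbenzofurans.

**Step 2**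
Reactants: 4 2-(4-methoxyphenyl)-1-benzofuran-5-carbaldehyde
Product: 6 (E)-3-[2-(4-methoxyphenyl)-1-benzofuran-5-yl]prop-2-enoic acid, via arylidenemalonic acid 5 (not isolated)
Conditions: malonic acid (2 equiv), pyridine, piperidine (cat.), 95 °C; then aq. HCl
Reagents that add atoms: malonic acid, OC(=O)CC(=O)O
Why: Knoevenagel condensation with decarboxylation in hot pyridine (Doebner modification) should give the thermodynamically preferred (E)-acrylic acid; the benzofuran and aryl ether are inert to these conditions.

**Step 3**
Reactants: 6 (E)-3-[2-(4-methoxyphenyl)-1-benzofuran-5-yl]prop-2-enoic acid; 7 2-iodo-5-methoxyphenol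
Product: 8 2-iodo-5-methoxyphenyl (E)-3-[2-(4-methoxyphenyl)-1-benzofuran-5-yl]prop-2-enoate
Conditions: DIC (1.2 equiv), DMAP (10 mol %), CH2Cl2, 0 °C → rt
Reagents that add atoms: none
Why: Steglich esterification, in which DIC activates the acid and DMAP passes the acyl group to the hindered but acidic phenol, is mild enough to leave the C–I bond and the (E)-alkene untouched.

**Step 4**
Reactants: 8 2-iodo-5-methoxyphenyl (E)-3-[2-(4-methoxyphenyl)-1-benzofuran-5-yl]prop-2-enoate
Product: 12 (2S)-7-methoxy-2-[2-(4-methoxyphenyl)-1-benzofuran-5-yl]-2,3-dihydro-4H-chromen-4-one, via arylmagnesium chloride 9 (not isolated), via chloromagnesium phenoxide 10 (not isolated), via 2'-hydroxychalcone 11 (not isolated)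
Conditions: iPrMgCl·LiCl (1.1 equiv), THF, −40 → 0 °C; 1 M HCl, 0 °C, phase cut into toluene, dried; then quinidine- or quinine-derived 9-epi thiourea 1-[3,5-bis(trifluoromethyl)phenyl]-3-(6'-methoxycinchonan-9-yl)thiourea (10 mol %, pseudoenantiomer giving the (2S) product), toluene, 0 °C → rt; filtration through silica
Reagents that add atoms: none
Why: Iodine–magnesium exchange at the C–I bond ortho to the acyloxy group gives arylmagnesium 9, whose carbanion attacks the ester carbonyl held next to it, so the acyl group moves from O1 to C4a (1,3-O→C shift) to give phenoxide 10, which stays open under basic conditions and gives chalcone 11 on acidic quench. The closest known reaction types are the halogen–metal-exchange-initiated anionic Fries rearrangement of ortho-haloaryl esters and the amine–thiourea-catalysed asymmetric intramolecular oxa-Michael addition of 2'-hydroxychalcones. Ring C then closes by 6-endo-trig oxa-Michael addition of O1 to C2. The C2 stereocentre is set by the catalyst: the thiourea binds the C4 carbonyl while the quinuclidine deprotonates and ion-pairs the phenol, so O1 should be delivered to one face of the enone β-carbon to give (S). The step needs chemoselectivity (exchange before the Grignard reagent adds to the ester or enoate), which the fast exchange of an iodide ortho to an acyloxy group at −40 °C should secure, and regioselectivity of acylation (C4a, para to OMe, with no 4-aryl-dihydrocoumarin as an acid-mediated union would give), which the position of the iodine fixes. Kinetic control of the closure (low temperature, catalyst removed on silica before equilibrium) should guard the enantiomeric purity against retro-oxa-Michael opening.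

**Compound list**
1 | 4-hydroxy-3-iodobenzaldehyde | O=Cc1ccc(O)c(I)c1 | starting material
2 | 1-ethynyl-4-methoxybenzene | C#Cc1ccc(OC)cc1 | starting material
3 | 4-hydroxy-3-[(4-methoxyphenyl)ethynyl]benzaldehyde | O=Cc1ccc(O)c(C#Cc2ccc(OC)cc2)c1 | intermediate (not isolated)
4 | 2-(4-methoxyphenyl)-1-benzofuran-5-carbaldehyde | COc1ccc(-c2cc3cc(C=O)ccc3o2)cc1 | intermediate
5 | 2-{[2-(4-methoxyphenyl)-1-benzofuran-5-yl]methylidene}propanedioic acid | COc1ccc(-c2cc3cc(C=C(C(=O)O)C(=O)O)ccc3o2)cc1 | intermediate (not isolated)
6 | (E)-3-[2-(4-methoxyphenyl)-1-benzofuran-5-yl]prop-2-enoic acid | COc1ccc(-c2cc3cc(/C=C/C(=O)O)ccc3o2)cc1 | intermediate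
7 | 2-iodo-5-methoxyphenol | COc1ccc(I)c(O)c1 | starting material
8 | 2-iodo-5-methoxyphenyl (E)-3-[2-(4-methoxyphenyl)-1-benzofuran-5-yl]prop-2-enoate | COc1ccc(-c2cc3cc(/C=C/C(=O)Oc4cc(OC)ccc4I)ccc3o2)cc1 | intermediate
9 | chloro{4-methoxy-2-[(E)-3-[2-(4-methoxyphenyl)-1-benzofuran-5-yl]prop-2-enoyloxy]phenyl}magnesium | COc1ccc(-c2cc3cc(/C=C/C(=O)Oc4cc(OC)ccc4[Mg]Cl)ccc3o2)cc1 | intermediate (not isolated)
10 | chloromagnesium 5-methoxy-2-[(E)-3-[2-(4-methoxyphenyl)-1-benzofuran-5-yl]prop-2-enoyl]phenoxide | COc1ccc(-c2cc3cc(/C=C/C(=O)c4ccc(OC)cc4O[Mg]Cl)ccc3o2)cc1 | intermediate (not isolated)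
11 | (E)-1-(2-hydroxy-4-methoxyphenyl)-3-[2-(4-methoxyphenyl)-1-benzofuran-5-yl]prop-2-en-1-one | COc1ccc(-c2cc3cc(/C=C/C(=O)c4ccc(OC)cc4O)ccc3o2)cc1 | intermediate (not isolated)
12 | (2S)-7-methoxy-2-[2-(4-methoxyphenyl)-1-benzofuran-5-yl]-2,3-dihydro-4H-chromen-4-one | COc1ccc(-c2cc3cc([C@@H]4CC(=O)c5ccc(OC)cc5O4)ccc3o2)cc1 | target

**Total step count:** 4
**Longest linear sequence:** 4 steps (1 → 4 → 6 → 8 → 12)

**Steps most likely to fail**

Step 4. The alkylmagnesium reagent may add to the aryl ester or the enoate in competition with the exchange. In the closure, facial selectivity may be poor for a chalcone that offers the catalyst only one binding point, and reversible ring opening may erode the enantiomeric purity or leave the closure incomplete. The fallback sets out from aldehyde 4 and returns at 12; it forms C2–C3 and O1–C2 instead. Commercial methyl 2-hydroxy-4-methoxybenzoate is condensed with the lithium enolate of tert-butyl acetate (LDA, THF, −78 → 0 °C, Claisen condensation) to give tert-butyl 3-(2-hydroxy-4-methoxyphenyl)-3-oxopropanoate F1. Knoevenagel condensation of this with 4 (piperidine, AcOH, toluene, 4 Å sieves) should give tert-butyl 2-(2-hydroxy-4-methoxybenzoyl)-3-[2-(4-methoxyphenyl)-1-benzofuran-5-yl]prop-2-enoate F2, in which the ester gives the thiourea catalyst two-point binding. Closure with one of the same two catalysts (10 mol %, pseudoenantiomer chosen for 2S, toluene, −25 °C) should give tert-butyl (2S)-7-methoxy-2-[2-(4-methoxyphenyl)-1-benzofuran-5-yl]-4-oxo-3,4-dihydro-2H-chromene-3-carboxylate F3 (C3 epimerisable). TsOH·H2O in toluene at 80 °C then removes the tert-butyl ester and carbon dioxide to give 12.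

Step 3. Acylation of the hindered ortho-iodophenol may be slow, so that the activated acid rearranges to the N-acylurea, or the activated aryl ester may be cleaved on work-up. The fallback sets out from phenol 7 (with aldehyde 4) and returns at 8, bypassing step 2. Phenol 7 is acylated with bromoacetyl bromide (pyridine, CH2Cl2, 0 °C) to give 2-iodo-5-methoxyphenyl bromoacetate F4. Michaelis–Arbuzov reaction with P(OEt)3 (neat, 110 °C) gives 2-iodo-5-methoxyphenyl (diethoxyphosphoryl)acetate F5. Horner–Wadsworth–Emmons olefination of 4 with this phosphonate (LiCl, DBU, MeCN, 0 °C → rt) should give the (E)-ester 8 directly.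

Step 1. The copper co-catalyst may dimerise the alkyne oxidatively, and the sequence may stall at the open alkynylphenol. The fallback sets out from alkyne 2 and returns at 4. Alkyne 2 is converted with CuI in aqueous ammonia and ethanol into the monovalent copper acetylide, copper (4-methoxyphenyl)acetylide F6. This is heated with iodophenol 1 in pyridine at 115 °C under nitrogen (Castro–Stephens coupling, which with ortho-iodophenols gives the benzofuran directly, without palladium or free alkyne).

**Further compounds**
F1 | step 4 | tert-butyl 3-(2-hydroxy-4-methoxyphenyl)-3-oxopropanoate | COc1ccc(C(=O)CC(=O)OC(C)(C)C)c(O)c1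
F2 | step 4 | tert-butyl 2-(2-hydroxy-4-methoxybenzoyl)-3-[2-(4-methoxyphenyl)-1-benzofuran-5-yl]prop-2-enoate | COc1ccc(-c2cc3cc(C=C(C(=O)OC(C)(C)C)C(=O)c4ccc(OC)cc4O)ccc3o2)cc1
F3 | step 4 | tert-butyl (2S)-7-methoxy-2-[2-(4-methoxyphenyl)-1-benzofuran-5-yl]-4-oxo-3,4-dihydro-2H-chromene-3-carboxylate | COc1ccc(-c2cc3cc([C@@H]4C(C(=O)OC(C)(C)C)C(=O)c5ccc(OC)cc5O4)ccc3o2)cc1
F4 | step 3 | 2-iodo-5-methoxyphenyl bromoacetate | COc1ccc(I)c(OC(=O)CBr)c1
F5 | step 3 | 2-iodo-5-methoxyphenyl (diethoxyphosphoryl)acetate | CCOP(=O)(OCC)CC(=O)Oc1cc(OC)ccc1I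
F6 | step 1 | copper (4-methoxyphenyl)acetylide | COc1ccc(C#C[Cu])cc1
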